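**Retrosynthetic overview**
- Azepanone last: N12–C13 by intramolecular reductive amination, C17–C16 by Pd-catalysed coupling of a C17 thioester with an alkylzinc reagent.
- Fused lactone by reduction of a C4 ketone and lactonisation; cyclopentene (C8=C9) by intramolecular aldol condensation of a 1,4-diketone.
- Key disconnection C18–C3: intermolecular Michael addition of a 5-substituted N-Boc-3-oxoproline allyl ester to (E)-1-nitrobut-1-ene, then nitro-Michael addition to methyl methacrylate and Nef reaction.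
- The 3-oxoproline comes from L-homoserine: Zn-mediated carbonyl allylation (side lactone), Masamune homologation, diazo transfer, Rh-catalysed N–H insertion.
- Ring order: side-chain lactone, pyrrolidine, cyclopentene, fused lactone, azepanone.

Assumption: the target is exactly the given SMILES; N-Boc-O-benzyl-L-homoserine and 2-(3-chloropropyl)-1,3-dioxolane are taken as catalogue chemicals.

Locants used in all names (taken from the target): C1–C2 ethyl; C3 (CH–Et); C4 (CH–O); O5–C6(=O)–C7(CH3) fused lactone; C8=C9; C10 (CH2); C11 (N–CH); N12; C13–C16 (CH2)4; C17 (C=O); C18 (quaternary C); C19 (O–CH), C20, C21 (CH–CH3), C22 (C=O) side lactone. Target = (3R,4S,7R,11S,18R,19S,21S).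

**Route**

Step 1
Reactants: 1 propanal; 2 nitromethane
Product: 3 1-nitrobutan-2-ol (racemic)
Conditions: MeNO2 (5 equiv), NaOH (10 mol%), EtOH/H2O, 0 °C → rt
Reagents that add atoms: none
Why: Henry (nitro-aldol) addition of the nitronate to the aldehyde; the racemic carbinol centre is removed in step 2.

Step 2
Reactants: 3 1-nitrobutan-2-ol
Product: 5 (E)-1-nitrobut-1-ene, via mesylate 4 (not isolated)
Conditions: MsCl (1.2 equiv), Et3N (2.5 equiv), CH2Cl2, −10 → 0 °C
Reagents that add atoms: none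
Why: Mesylation and E1cB elimination of the β-nitro mesylate give the conjugated, thermodynamically favoured (E)-nitroalkene.

Step 3
Reactants: 6 Meldrum's acid
Product: 7 monoallyl malonate [3-oxo-3-(prop-2-en-1-yloxy)propanoic acid]
Conditions: allyl alcohol (1.2 equiv), toluene, 100 °C
Reagents that add atoms: allyl alcohol (C=CCO)
Why: Thermal alcoholysis of Meldrum's acid opens the ring to the malonic half ester with loss of acetone.

Step 4
Reactants: 8 2-(3-chloropropyl)-1,3-dioxolane
Product: 10 [3-(1,3-dioxolan-2-yl)propyl]zinc chloride (THF solution), via Grignard reagent 9 (not isolated)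
Conditions: Mg, I2 (cat.), THF, 50 °C; then ZnCl2 (1.1 equiv), THF, 0 °C
Reagents that add atoms: zinc dichloride (Cl[Zn]Cl)
Why: Grignard formation and transmetalation to zinc give an alkylzinc that tolerates lactones and carbamates in the later Fukuyama coupling.

Step 5
Reactants: 11 N-Boc-O-benzyl-L-homoserine
Product: 13 tert-butyl N-[(2S)-4-(benzyloxy)-1-hydroxybutan-2-yl]carbamate, via mixed anhydride 12 (not isolated)
Conditions: i-BuOCOCl, N-methylmorpholine, THF, −15 °C; then NaBH4, H2O, 0 °C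
Reagents that add atoms: none
Why: Mixed-anhydride activation and chemoselective borohydride reduction of the carboxyl group; C11 (S, from L-homoserine) is untouched.

Step 6
Reactants: 13 amino alcohol
Product: 14 tert-butyl N-[(2S)-4-(benzyloxy)-1-oxobutan-2-yl]carbamate
Conditions: Dess–Martin periodinane, NaHCO3, CH2Cl2, 0 °C → rt
Reagents that add atoms: none
Why: Buffered Dess–Martin oxidation gives the N-Boc α-amino aldehyde without epimerising C11; it is used at once.

Step 7
Reactants: 14 amino aldehyde; 15 ethyl 2-(bromomethyl)acrylate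
Product: 18 tert-butyl N-[(1S)-3-(benzyloxy)-1-[(2S)-4-methylidene-5-oxooxolan-2-yl]propyl]carbamate, via allylzinc bromide 16 (not isolated), via hydroxy ester 17 (not isolated)
Conditions: Zn dust, THF/sat. aq NH4Cl (1:1), 0 °C → rt; then PPTS (10 mol%), toluene, 60 °C
Reagents that add atoms: none
Why: Barbier-type carbonyl allylation in which zinc chelates the N–H carbamate and the aldehyde (Cram-chelate), so the allyl group adds to give the syn (threo) amino alcohol, C19 = S; acid-catalysed lactonisation then gives the α-methylene-γ-butyrolactone.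

Step 8
Reactants: 18 α-methylene lactone
Product: 19 tert-butyl N-[(1S)-3-hydroxy-1-[(2S,4S)-4-methyl-5-oxooxolan-2-yl]propyl]carbamate
Conditions: H2 (1 atm), 10% Pd/C, EtOH, rt
Reagents that add atoms: none
Why: Heterogeneous hydrogenation delivers hydrogen to the lactone face opposite the C19 substituent, giving the cis lactone (C21 = S), and hydrogenolyses the benzyl ether in the same operation.

Step 9
Reactants: 19 hydroxy lactone
Product: 21 (3S)-3-[(tert-butoxycarbonyl)amino]-3-[(2S,4S)-4-methyl-5-oxooxolan-2-yl]propanoic acid, via aldehyde 20 (not isolated)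
Conditions: TEMPO (0.2 equiv), PhI(OAc)2 (2.5 equiv), MeCN/H2O (1:1), rt
Reagents that add atoms: water (O)
Why: Oxoammonium (TEMPO) oxidation of the primary alcohol through the aldehyde hydrate to the acid; carbamate and lactone are inert.

Step 10
Reactants: 21 β-amino acid; 7 monoallyl malonate
Product: 24 allyl (5S)-5-[(tert-butoxycarbonyl)amino]-5-[(2S,4S)-4-methyl-5-oxooxolan-2-yl]-3-oxopentanoate, via acyl imidazolide 22 (not isolated), via acylmalonate 23 (not isolated)
Conditions: CDI (1.1 equiv), THF, rt; then 7 (2 equiv), MgCl2 (2 equiv), Et3N (4 equiv), THF/MeCN, rt → 40 °C; aq citric acid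
Reagents that add atoms: none
Why: Masamune–Brooks decarboxylative Claisen condensation of the acyl imidazolide with the magnesium malonate half ester under near-neutral conditions, which leaves the lactone and C11 intact.

Step 11
Reactants: 24 β-keto ester
Product: 25 allyl (5S)-5-[(tert-butoxycarbonyl)amino]-2-diazo-5-[(2S,4S)-4-methyl-5-oxooxolan-2-yl]-3-oxopentanoate
Conditions: 4-acetamidobenzenesulfonyl azide (1.2 equiv), Et3N, MeCN, 0 °C → rt
Reagents that add atoms: 4-acetamidobenzenesulfonyl azide (CC(=O)Nc1ccc(cc1)S(=O)(=O)N=[N+]=[N-])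
Why: Regitz diazo transfer to the active methylene (C18) of the β-keto ester.

Step 12
Reactants: 25 diazo keto ester
Product: 26 2-allyl 1-tert-butyl (5S)-5-[(2S,4S)-4-methyl-5-oxooxolan-2-yl]-3-oxopyrrolidine-1,2-dicarboxylate (C18 epimers and enol)
Conditions: Rh2(OAc)4 (2 mol%), toluene, 80 °C
Reagents that add atoms: none
Why: Intramolecular N–H insertion of the rhodium carbenoid into the carbamate closes the five-membered ring (N12–C18); C18 is still enolisable, so its configuration is irrelevant here.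

Step 13
Reactants: 26 N-Boc-3-oxoproline allyl ester; 5 (E)-1-nitrobut-1-ene
Product: 27 2-allyl 1-tert-butyl (2R,5S)-5-[(2S,4S)-4-methyl-5-oxooxolan-2-yl]-2-(1-nitrobutan-2-yl)-3-oxopyrrolidine-1,2-dicarboxylate (C3 epimers)
Conditions: 5 (1.5 equiv), Et3N (0.2 equiv), toluene, −20 → 0 °C
Reagents that add atoms: none
Why: Key intermolecular Michael addition of the β-keto ester enolate to the nitroalkene; A(1,3) strain with N-Boc holds the C11 lactonyl group pseudoaxial, so the nitroalkene adds to the opposite face and sets quaternary C18 as R (C3 branch trans to C19), while C3 forms as a mixture that is equilibrated in step 16.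

Step 14
Reactants: 27 Michael adduct; 28 methyl methacrylate
Product: 29 2-allyl 1-tert-butyl (2R,5S)-2-(7-methoxy-6-methyl-4-nitro-7-oxoheptan-3-yl)-5-[(2S,4S)-4-methyl-5-oxooxolan-2-yl]-3-oxopyrrolidine-1,2-dicarboxylate (mixture at C3/C4/C7)
Conditions: 28 (5 equiv), DBU (0.5 equiv), MeCN, 0 °C → rt
Reagents that add atoms: none
Why: Nitro-Michael addition of the primary nitronate to the methacrylate forms C4–C8; C4 becomes a ketone in step 15 and C7 is set in step 18, so neither needs control here.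

Step 15
Reactants: 29 γ-nitro ester
Product: 31 2-allyl 1-tert-butyl (2R,5S)-2-(7-methoxy-6-methyl-4,7-dioxoheptan-3-yl)-5-[(2S,4S)-4-methyl-5-oxooxolan-2-yl]-3-oxopyrrolidine-1,2-dicarboxylate (mixture at C3/C7), via nitronate salt 30 (not isolated)
Conditions: DBU (1.1 equiv), THF, 0 °C; then aq TiCl3 (5 equiv), NH4OAc buffer (pH 5–6), THF/H2O, 0 °C → rt
Reagents that add atoms: water (O)
Why: McMurry-type reductive Nef reaction: the nitronate is reduced by TiCl3 to the imine, which hydrolyses at buffered pH to the C4 ketone without retro-Claisen cleavage of the quaternary β-keto ester.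

Step 16
Reactants: 31 1,4-diketone
Product: 33 bicyclic enone (N-Boc cyclopenta[b]pyrrol-5-one; 3R,11S,18R,19S,21S; C7 epimers), via aldol adduct 32 (not isolated)
Conditions: pyrrolidine (0.5 equiv), AcOH (0.5 equiv), toluene, 70 °C; then DBU (0.2 equiv), rt
Reagents that add atoms: none
Why: Amine-catalysed intramolecular aldol condensation of C8 onto the C9 ketone (five-membered ring; the bridged alternative cannot dehydrate); the DBU finish equilibrates C3, α to the C4 ketone, to the exo (convex-face) ethyl epimer cis to the angular ester, 3R.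

Step 17
Reactants: 33 bicyclic enone
Product: 35 N-Boc tricyclic lactone allyl ester (3R,4S,11S,18R,19S,21S; C7 epimers), via allylic alcohol 34 (not isolated)
Conditions: NaBH4, CeCl3·7H2O, MeOH, −78 °C; then PPTS (10 mol%), toluene, 50 °C
Reagents that add atoms: none
Why: Luche 1,2-reduction: the small hydride attacks the convex face, syn to the exo ethyl group (as in 2-alkylcyclopentanones) and away from the N-Boc-bearing face, giving the 4S alcohol trans to ethyl, which lactonises onto the methyl ester with retention.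

Step 18
Reactants: 35 lactone (C7 mixture)
Product: 37 N-Boc tricyclic lactone allyl ester (3R,4S,7R,11S,18R,19S,21S), via potassium dienolate 36 (not isolated)
Conditions: KN(SiMe3)2 (1.05 equiv), THF, −78 °C, 20 min; then AcOH in THF, −78 °C
Reagents that add atoms: none
Why: Deprotonation of the most acidic C–H (allylic lactone α-H) and kinetic α-protonation of the dienolate from the convex face (the face of H4) give 7R and keep C8=C9 out of conjugation; the minor 7-epimer is separated and recycled through the same step.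

Step 19
Reactants: 37 allyl ester
Product: 38 C17 carboxylic acid (3R,4S,7R,11S,18R,19S,21S)
Conditions: Pd(PPh3)4 (5 mol%), morpholine (3 equiv), THF, rt
Reagents that add atoms: none
Why: Palladium-catalysed allyl transfer (Tsuji–Trost deallylation) to morpholine frees only the allyl ester; Boc, both lactones and the hindered tetrasubstituted alkene are untouched.

Step 20
Reactants: 38 acid
Product: 39 C17 S-ethyl thioester (3R,4S,7R,11S,18R,19S,21S)
Conditions: EtSH (5 equiv), EDC·HCl (2 equiv), DMAP (0.5 equiv), CH2Cl2, 0 °C → rt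
Reagents that add atoms: ethanethiol (CCS)
Why: Steglich-type carbodiimide/DMAP thioesterification; the acid has no α-hydrogen, so nothing can epimerise.

Step 21
Reactants: 39 thioester; 10 [3-(1,3-dioxolan-2-yl)propyl]zinc chloride
Product: 40 C17 ketone carrying the 3-(1,3-dioxolan-2-yl)propyl chain (3R,4S,7R,11S,18R,19S,21S)
Conditions: 10 (3 equiv), PdCl2(PPh3)2 (10 mol%), toluene/THF, rt → 40 °C
Reagents that add atoms: none
Why: Fukuyama coupling (acyl–palladium from the thioester, transmetalation with the alkylzinc) forms C17–C16 chemoselectively in the presence of two lactones and the carbamate.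

Step 22
Reactants: 40 keto acetal
Product: 43 CNP0315436.2 (target), via ammonium aldehyde 41 (not isolated), via cyclic iminium salt 42 (not isolated)
Conditions: TFA/CH2Cl2/H2O (10:10:1), 0 °C → rt; evaporate; then NaBH(OAc)3 (3 equiv), NaOAc, ClCH2CH2Cl, rt
Reagents that add atoms: none
Why: Acid removes Boc and the dioxolane, the ammonium aldehyde condenses to the seven-membered iminium and intramolecular reductive amination closes the azepanone; the medium stays acidic, so the free amine cannot attack the side lactone, and no stereocentre is touched.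

**Compound list**

1 | propanal | CCC=O | starting material
2 | nitromethane | C[N+](=O)[O-] | starting material
3 | 1-nitrobutan-2-ol (racemic) | CCC(O)C[N+](=O)[O-] | intermediate
4 | 1-nitrobutan-2-yl methanesulfonate (not isolated) | CCC(OS(C)(=O)=O)C[N+](=O)[O-] | intermediate
5 | (E)-1-nitrobut-1-ene | CC/C=C/[N+](=O)[O-] | intermediate
6 | Meldrum's acid (2,2-dimethyl-1,3-dioxane-4,6-dione) | CC1(C)OC(=O)CC(=O)O1 | starting material
7 | monoallyl malonate | OC(=O)CC(=O)OCC=C | intermediate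
8 | 2-(3-chloropropyl)-1,3-dioxolane | ClCCCC1OCCO1 | starting material
9 | [3-(1,3-dioxolan-2-yl)propyl]magnesium chloride (not isolated) | Cl[Mg]CCCC1OCCO1 | intermediate
10 | [3-(1,3-dioxolan-2-yl)propyl]zinc chloride | Cl[Zn]CCCC1OCCO1 | intermediate
11 | N-Boc-O-benzyl-L-homoserine | CC(C)(C)OC(=O)N[C@@H](CCOCc1ccccc1)C(=O)O | starting material
12 | isobutyl carbonic mixed anhydride of 11 (not isolated) | CC(C)(C)OC(=O)N[C@@H](CCOCc1ccccc1)C(=O)OC(=O)OCC(C)C | intermediate
13 | tert-butyl N-[(2S)-4-(benzyloxy)-1-hydroxybutan-2-yl]carbamate | CC(C)(C)OC(=O)N[C@@H](CCOCc1ccccc1)CO | intermediate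
14 | tert-butyl N-[(2S)-4-(benzyloxy)-1-oxobutan-2-yl]carbamate | CC(C)(C)OC(=O)N[C@@H](CCOCc1ccccc1)C=O | intermediate
15 | ethyl 2-(bromomethyl)acrylate | CCOC(=O)C(=C)CBr | starting material
16 | [2-(ethoxycarbonyl)prop-2-en-1-yl]zinc bromide (not isolated) | CCOC(=O)C(=C)C[Zn]Br | intermediate
17 | ethyl (4S,5S)-7-(benzyloxy)-5-[(tert-butoxycarbonyl)amino]-4-hydroxy-2-methylideneheptanoate (not isolated) | CC(C)(C)OC(=O)N[C@@H](CCOCc1ccccc1)[C@@H](O)CC(=C)C(=O)OCC | intermediate
18 | tert-butyl N-[(1S)-3-(benzyloxy)-1-[(2S)-4-methylidene-5-oxooxolan-2-yl]propyl]carbamate | CC(C)(C)OC(=O)N[C@@H](CCOCc1ccccc1)[C@@H]2CC(=C)C(=O)O2 | intermediate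
19 | tert-butyl N-[(1S)-3-hydroxy-1-[(2S,4S)-4-methyl-5-oxooxolan-2-yl]propyl]carbamate | CC(C)(C)OC(=O)N[C@@H](CCO)[C@@H]1C[C@H](C)C(=O)O1 | intermediate
20 | tert-butyl N-[(1S)-1-[(2S,4S)-4-methyl-5-oxooxolan-2-yl]-3-oxopropyl]carbamate (not isolated) | CC(C)(C)OC(=O)N[C@@H](CC=O)[C@@H]1C[C@H](C)C(=O)O1 | intermediate
21 | (3S)-3-[(tert-butoxycarbonyl)amino]-3-[(2S,4S)-4-methyl-5-oxooxolan-2-yl]propanoic acid | CC(C)(C)OC(=O)N[C@@H](CC(=O)O)[C@@H]1C[C@H](C)C(=O)O1 | intermediate
22 | acyl imidazolide of 21 (not isolated) | CC(C)(C)OC(=O)N[C@@H](CC(=O)n1ccnc1)[C@@H]2C[C@H](C)C(=O)O2 | intermediate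
23 | 2-acylmalonic acid monoallyl ester from 22 and 7 (magnesium chelate; not isolated) | CC(C)(C)OC(=O)N[C@@H](CC(=O)C(C(=O)O)C(=O)OCC=C)[C@@H]1C[C@H](C)C(=O)O1 | intermediate
24 | allyl (5S)-5-[(tert-butoxycarbonyl)amino]-5-[(2S,4S)-4-methyl-5-oxooxolan-2-yl]-3-oxopentanoate | CC(C)(C)OC(=O)N[C@@H](CC(=O)CC(=O)OCC=C)[C@@H]1C[C@H](C)C(=O)O1 | intermediate
25 | allyl (5S)-5-[(tert-butoxycarbonyl)amino]-2-diazo-5-[(2S,4S)-4-methyl-5-oxooxolan-2-yl]-3-oxopentanoate | CC(C)(C)OC(=O)N[C@@H](CC(=O)C(=[N+]=[N-])C(=O)OCC=C)[C@@H]1C[C@H](C)C(=O)O1 | intermediate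
26 | 2-allyl 1-tert-butyl (5S)-5-[(2S,4S)-4-methyl-5-oxooxolan-2-yl]-3-oxopyrrolidine-1,2-dicarboxylate (C18 epimers and enol) | CC(C)(C)OC(=O)N1C(C(=O)OCC=C)C(=O)C[C@H]1[C@@H]2C[C@H](C)C(=O)O2 | intermediate
27 | 2-allyl 1-tert-butyl (2R,5S)-5-[(2S,4S)-4-methyl-5-oxooxolan-2-yl]-2-(1-nitrobutan-2-yl)-3-oxopyrrolidine-1,2-dicarboxylate (C3 epimers) | CC(C)(C)OC(=O)N1[C@@](C(CC)C[N+](=O)[O-])(C(=O)OCC=C)C(=O)C[C@H]1[C@@H]2C[C@H](C)C(=O)O2 | intermediate
28 | methyl methacrylate | COC(=O)C(C)=C | starting material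
29 | 2-allyl 1-tert-butyl (2R,5S)-2-(7-methoxy-6-methyl-4-nitro-7-oxoheptan-3-yl)-5-[(2S,4S)-4-methyl-5-oxooxolan-2-yl]-3-oxopyrrolidine-1,2-dicarboxylate (mixture at C3, C4, C7) | CC(C)(C)OC(=O)N1[C@@](C(CC)C(CC(C)C(=O)OC)[N+](=O)[O-])(C(=O)OCC=C)C(=O)C[C@H]1[C@@H]2C[C@H](C)C(=O)O2 | intermediate
30 | DBU-H+ nitronate of 29 (not isolated) | CC(C)(C)OC(=O)N1[C@@](C(CC)C(CC(C)C(=O)OC)=[N+]([O-])[O-])(C(=O)OCC=C)C(=O)C[C@H]1[C@@H]2C[C@H](C)C(=O)O2.C1CCC2=[NH+]CCCN2CC1 | intermediate
31 | 2-allyl 1-tert-butyl (2R,5S)-2-(7-methoxy-6-methyl-4,7-dioxoheptan-3-yl)-5-[(2S,4S)-4-methyl-5-oxooxolan-2-yl]-3-oxopyrrolidine-1,2-dicarboxylate (mixture at C3, C7) | CC(C)(C)OC(=O)N1[C@@](C(CC)C(=O)CC(C)C(=O)OC)(C(=O)OCC=C)C(=O)C[C@H]1[C@@H]2C[C@H](C)C(=O)O2 | intermediate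
32 | aldol adduct: bicyclic β-hydroxy ketone with C9–OH and C8–C9 bond formed (not isolated; mixture at C3, C7, C8, C9) | CC(C)(C)OC(=O)N1[C@H]([C@@H]3C[C@H](C)C(=O)O3)CC2(O)C(C(C)C(=O)OC)C(=O)C(CC)[C@@]12C(=O)OCC=C | intermediate
33 | bicyclic enone: N-Boc cyclopenta[b]pyrrol-5-one with C8=C9, C4 ketone, 18-CO2allyl, 3-ethyl, C8–CH(CH3)CO2CH3 and 11-lactonyl; (3R,11S,18R,19S,21S), C7 epimers | CC(C)(C)OC(=O)N1[C@H]([C@@H]3C[C@H](C)C(=O)O3)CC2=C(C(C)C(=O)OC)C(=O)[C@H](CC)[C@@]12C(=O)OCC=C | intermediate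
34 | (4S)-allylic alcohol from 33 (not isolated); (3R,4S,11S,18R,19S,21S), C7 epimers | CC(C)(C)OC(=O)N1[C@H]([C@@H]3C[C@H](C)C(=O)O3)CC2=C(C(C)C(=O)OC)[C@@H](O)[C@H](CC)[C@@]12C(=O)OCC=C | intermediate
35 | N-Boc tricyclic lactone, 18-CO2allyl; (3R,4S,11S,18R,19S,21S), C7 epimers | CC(C)(C)OC(=O)N1[C@H]([C@@H]3C[C@H](C)C(=O)O3)CC2=C4C(C)C(=O)O[C@H]4[C@H](CC)[C@@]12C(=O)OCC=C | intermediate
36 | potassium dienolate of 35 (not isolated) | [K+].CC(C)(C)OC(=O)N1[C@H]([C@@H]3C[C@H](C)C(=O)O3)CC2=C4C(C)=C([O-])O[C@H]4[C@H](CC)[C@@]12C(=O)OCC=C | intermediate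
37 | N-Boc tricyclic lactone, 18-CO2allyl; (3R,4S,7R,11S,18R,19S,21S) | CC(C)(C)OC(=O)N1[C@H]([C@@H]3C[C@H](C)C(=O)O3)CC2=C4[C@@H](C)C(=O)O[C@H]4[C@H](CC)[C@@]12C(=O)OCC=C | intermediate
38 | N-Boc tricyclic lactone C17 carboxylic acid; (3R,4S,7R,11S,18R,19S,21S) | CC(C)(C)OC(=O)N1[C@H]([C@@H]3C[C@H](C)C(=O)O3)CC2=C4[C@@H](C)C(=O)O[C@H]4[C@H](CC)[C@@]12C(=O)O | intermediate
39 | N-Boc tricyclic lactone C17 S-ethyl thioester; (3R,4S,7R,11S,18R,19S,21S) | CC(C)(C)OC(=O)N1[C@H]([C@@H]3C[C@H](C)C(=O)O3)CC2=C4[C@@H](C)C(=O)O[C@H]4[C@H](CC)[C@@]12C(=O)SCC | intermediate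
40 | N-Boc tricyclic lactone C17 ketone with 3-(1,3-dioxolan-2-yl)propyl chain; (3R,4S,7R,11S,18R,19S,21S) | CC(C)(C)OC(=O)N1[C@H]([C@@H]3C[C@H](C)C(=O)O3)CC2=C4[C@@H](C)C(=O)O[C@H]4[C@H](CC)[C@@]12C(=O)CCCC5OCCO5 | intermediate
41 | secondary ammonium trifluoroacetate with C17 ketone and C13 aldehyde (not isolated) | [NH2+]1[C@H]([C@@H]3C[C@H](C)C(=O)O3)CC2=C4[C@@H](C)C(=O)O[C@H]4[C@H](CC)[C@@]12C(=O)CCCC=O.[O-]C(=O)C(F)(F)F | intermediate
42 | cyclic N12=C13 iminium trifluoroacetate (not isolated) | [N+]15[C@H]([C@@H]3C[C@H](C)C(=O)O3)CC2=C4[C@@H](C)C(=O)O[C@H]4[C@H](CC)[C@@]12C(=O)CCCC=5.[O-]C(=O)C(F)(F)F | intermediate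
43 | CNP0315436.2; (3R,4S,7R,11S,18R,19S,21S) | CC[C@H]1[C@@H]2OC(=O)[C@H](C)C2=C2C[C@@H]([C@@H]3C[C@H](C)C(=O)O3)N3CCCCC(=O)[C@]213 | target

**Count**

Total steps: 22. Longest linear sequence: 18 steps (11 → 43, steps 5–22). Steps 1–2, 3 and 4 are side branches that supply 5, 7 and 10.

**Steps most likely to fail, with fallbacks**

Step 13 (key Michael addition). The risks are insufficient face selectivity at C18 and base-induced oligomerisation or retro-addition of the nitroalkene. The fallback replaces enolate chemistry with a Lewis-acid Mukaiyama–Michael reaction. Setting out from 26, silylation (Me3SiCl, Et3N, CH2Cl2, 0 °C) gives the trimethylsilyl enol ether of the β-keto ester F1. F1 adds to 5 with SnCl4 in CH2Cl2 at −78 °C through an open transition state, again anti to the C11 substituent but at low temperature and without reversible base-mediated steps. Aqueous work-up of the silyl nitronate comes back to the route at 27.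

Step 17 (C4 configuration). The risk is that hydride addition gives mainly the C4 epimer. The fallback reaches C4 by inversion instead of direct reduction. Setting out from 33, reduction with LiBH(s-Bu)3 in THF at −78 °C (bulky hydride, attack anti to the ethyl group) and a cold quench give the (4R)-hydroxy ester F2, isolated before it lactonises. Mitsunobu reaction (4-nitrobenzoic acid, PPh3, DIAD, THF, 0 °C) inverts C4 to the (4S)-4-nitrobenzoate F3. K2CO3 in MeOH at 0 °C removes the benzoate, and the liberated (4S)-alkoxide closes the lactone, coming back at 35.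

Step 21 (Fukuyama coupling at the quaternary thioester). The risk is that the hindered thioester reacts too slowly with palladium and the alkylzinc. The fallback uses chelation-activated acyl substitution (Mukaiyama ketone synthesis) in place of cross-coupling. Setting out from 38, 2,2'-dipyridyl disulfide and PPh3 in CH2Cl2 give the S-(pyridin-2-yl) thioester F4. Treating F4 in THF at −78 °C with Grignard reagent 9 (1.1 equiv) gives the ketone much faster than the Grignard attacks the lactones or the carbamate, and comes back at 40.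

**Further compounds**

F1 | step 13 | 2-allyl 1-tert-butyl (5S)-5-[(2S,4S)-4-methyl-5-oxooxolan-2-yl]-3-[(trimethylsilyl)oxy]-4,5-dihydro-1H-pyrrole-1,2-dicarboxylate | CC(C)(C)OC(=O)N1C(C(=O)OCC=C)=C(O[Si](C)(C)C)C[C@H]1[C@@H]2C[C@H](C)C(=O)O2
F2 | step 17 | (4R)-epimer of allylic alcohol 34; (3R,4R,11S,18R,19S,21S), C7 epimers | CC(C)(C)OC(=O)N1[C@H]([C@@H]3C[C@H](C)C(=O)O3)CC2=C(C(C)C(=O)OC)[C@H](O)[C@H](CC)[C@@]12C(=O)OCC=C
F3 | step 17 | (4S)-4-nitrobenzoate of allylic alcohol 34; (3R,4S,11S,18R,19S,21S), C7 epimers | CC(C)(C)OC(=O)N1[C@H]([C@@H]3C[C@H](C)C(=O)O3)CC2=C(C(C)C(=O)OC)[C@@H](OC(=O)c5ccc(cc5)[N+](=O)[O-])[C@H](CC)[C@@]12C(=O)OCC=C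
F4 | step 21 | S-(pyridin-2-yl) thioester of acid 38; (3R,4S,7R,11S,18R,19S,21S) | CC(C)(C)OC(=O)N1[C@H]([C@@H]3C[C@H](C)C(=O)O3)CC2=C4[C@@H](C)C(=O)O[C@H]4[C@H](CC)[C@@]12C(=O)Sc5ccccn5
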